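**Plan**

- Retrosynthesis: after unmasking the C5 phenol (MOM ether) and the C1' ketone (1,3-dithiane), the side chain is cut at C1'–C2', between the acyl carbon on C6 of the chromene and the CH2 group. The cut is available because the C1' carbonyl and the C3' carbinol (CHOH–Ph) stand 1,3 to each other, the pattern left when an acyl anion opens a terminal epoxide.
- The aryl fragment is then cut at O1–C2 and C4–C4a of the pyran ring, back to 2,4-dihydroxy-6-methoxybenzaldehyde and prenal.
- Forward: the pyran ring is fused onto the purchased benzene ring first (the only ring formed). The formyl group on C6 becomes a dithiane, the C5 phenol a MOM ether, the lithiated dithiane is joined to (R)-styrene oxide, and the two masks are then removed.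
- Stereochemistry: the single stereocentre (C3', S) is bought as (R)-styrene oxide. Its C–O bond is never broken; the descriptor changes only through the CIP priorities.

Key step: step 4

Remark: 2,4-dihydroxy-6-methoxybenzaldehyde is taken as a purchasable compound; the chromene is numbered O1, C2 … C8a and the side chain C1' (C=O), C2' (CH2), C3' (CHOH).

**Route**

Step 1
Reactants: 1 2,4-dihydroxy-6-methoxybenzaldehyde; 2 3-methylbut-2-enal (prenal)
Product: 4 5-hydroxy-7-methoxy-2,2-dimethyl-2H-chromene-6-carbaldehyde, via quinone methide 3 (not isolated)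
Conditions: prenal (2 equiv), ethylenediammonium diacetate (EDDA, 0.2 equiv), toluene, reflux
Reagents that add atoms: none
Why: The amine salt turns prenal into an iminium ion that is attacked by C3 of 1 (the carbon between the two hydroxyls, favoured because chelation of the 2-OH to the formyl group fixes enol character in the C3–C4 bond), loss of the amine gives quinone methide 3, and its oxa-6π electrocyclisation onto the free 4-oxygen closes the pyran ring (Knoevenagel-type condensation/electrocyclisation, a formal [3+3] chromene annulation).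

Step 2
Reactants: 4 5-hydroxy-7-methoxy-2,2-dimethyl-2H-chromene-6-carbaldehyde; 5 propane-1,3-dithiol
Product: 6 6-(1,3-dithian-2-yl)-7-methoxy-2,2-dimethyl-2H-chromen-5-ol
Conditions: propane-1,3-dithiol (1.2 equiv), BF3·OEt2 (0.3 equiv), CH2Cl2, 0 °C → rt
Reagents that add atoms: none
Why: Lewis-acid-catalysed dithioacetalisation of an aryl aldehyde, run with substoichiometric BF3·OEt2 in the cold so that thiol should not add to the acid-sensitive chromene double bond, and placed before the MOM protection because a MOM ether would not survive thiol and Lewis acid.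

Step 3
Reactants: 6 6-(1,3-dithian-2-yl)-7-methoxy-2,2-dimethyl-2H-chromen-5-ol
Product: 8 2-[7-methoxy-5-(methoxymethoxy)-2,2-dimethyl-2H-chromen-6-yl]-1,3-dithiane, via sodium phenoxide 7 (not isolated)
Conditions: NaH (1.2 equiv), DMF, 0 °C; then MOMCl (1.2 equiv), 0 °C → rt
Reagents that add atoms: chloromethyl methyl ether (MOMCl), COCCl
Why: Williamson-type O-alkylation of phenoxide 7 by the hard electrophile MOMCl (MOM protection), under conditions too weakly basic to touch the dithiane C–H; MOM is chosen because it withstands n-BuLi, can hold lithium near the metalation site and leaves under mild acid once the ortho ketone is present.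

Step 4
Reactants: 8 2-[7-methoxy-5-(methoxymethoxy)-2,2-dimethyl-2H-chromen-6-yl]-1,3-dithiane; 9 (R)-styrene oxide
Product: 12 (1S)-2-{2-[7-methoxy-5-(methoxymethoxy)-2,2-dimethyl-2H-chromen-6-yl]-1,3-dithian-2-yl}-1-phenylethan-1-ol, via 2-lithio-1,3-dithiane 10 (not isolated), via lithium alkoxide 11 (not isolated)
Conditions: n-BuLi (1.05 equiv), THF, −78 → −20 °C; then 9 (1.3 equiv), −20 °C → rt; aq. NH4Cl
Reagents that add atoms: none
Why: n-BuLi removes the dithiane C2–H, which is acidified by two sulfur atoms and the aryl group and flanked by the lithium-binding OMOM and OMe oxygens; the tertiary carbanion 10 then attacks the CH2 carbon of epoxide 9 from the rear in a strain-driven SN2 opening that forms the C1'–C2' bond and leaves alkoxide 11, protonated on quench. The closest known reaction type is the Corey–Seebach alkylation of 2-aryl-2-lithio-1,3-dithianes with terminal epoxides. No ring is closed and no stereocentre is created: the C3' centre arrives intact from 9 because its C–O bond is not broken, and the label changes from R to S only because the CH2 group loses its oxygen and drops below phenyl in priority. The step needs attack at the terminal carbon and not at the benzylic one, which the bulk of the tertiary anion and the absence of any Lewis acid should secure. It also needs metalation at the dithiane and not at ring position C8, which the far higher acidity of the dithiane C–H should secure, with metalation completed before 9 is added so that no free n-BuLi meets the epoxide. Because the carbonyl is still masked, retro-aldol cleavage and loss of water from the new 1,3-oxygenated chain cannot occur during the coupling.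

Step 5
Reactants: 12 (1S)-2-{2-[7-methoxy-5-(methoxymethoxy)-2,2-dimethyl-2H-chromen-6-yl]-1,3-dithian-2-yl}-1-phenylethan-1-ol
Product: 13 (3S)-3-hydroxy-1-[7-methoxy-5-(methoxymethoxy)-2,2-dimethyl-2H-chromen-6-yl]-3-phenylpropan-1-one
Conditions: MeI (excess), CaCO3, MeCN–H2O (9:1), 40 °C
Reagents that add atoms: water, O
Why: Alkylative dithiane hydrolysis, in which S-methylation makes one sulfur a leaving group, water captures the aryl-stabilised thionium ion and CaCO3 takes up the HI; the method is non-oxidative and near neutral, so the electron-rich arene, the chromene double bond, the MOM acetal and the C3' carbinol should be left alone.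

Step 6
Reactants: 13 (3S)-3-hydroxy-1-[7-methoxy-5-(methoxymethoxy)-2,2-dimethyl-2H-chromen-6-yl]-3-phenylpropan-1-one
Product: 14 (3S)-3-hydroxy-1-(5-hydroxy-7-methoxy-2,2-dimethyl-2H-chromen-6-yl)-3-phenylpropan-1-one (target)
Conditions: aq. HCl (2 M), THF, rt to 40 °C
Reagents that add atoms: none
Why: Acid-catalysed hydrolysis of the MOM acetal, especially easy for a phenol ortho to a ketone because the freed OH is held in a hydrogen bond to the carbonyl, so dilute acid near room temperature should suffice without dehydrating the β-hydroxy ketone or ionising the C3' centre.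

**Compound list**

1 | 2,4-dihydroxy-6-methoxybenzaldehyde | COc1cc(O)cc(O)c1C=O | starting material
2 | 3-methylbut-2-enal (prenal) | CC(C)=CC=O | starting material
3 | quinone methide 2-hydroxy-6-methoxy-3-(3-methylbut-2-en-1-ylidene)-4-oxocyclohexa-1,5-diene-1-carbaldehyde (formed in the flask) | O=CC1=C(O)C(=CC=C(C)C)C(=O)C=C1OC | intermediate
4 | 5-hydroxy-7-methoxy-2,2-dimethyl-2H-chromene-6-carbaldehyde | COc1cc2OC(C)(C)C=Cc2c(O)c1C=O | intermediate
5 | propane-1,3-dithiol | SCCCS | starting material
6 | 6-(1,3-dithian-2-yl)-7-methoxy-2,2-dimethyl-2H-chromen-5-ol | COc1cc2OC(C)(C)C=Cc2c(O)c1C1SCCCS1 | intermediate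
7 | sodium 6-(1,3-dithian-2-yl)-7-methoxy-2,2-dimethyl-2H-chromen-5-olate (formed in the flask) | COc1cc2OC(C)(C)C=Cc2c([O-])c1C1SCCCS1.[Na+] | intermediate
8 | 2-[7-methoxy-5-(methoxymethoxy)-2,2-dimethyl-2H-chromen-6-yl]-1,3-dithiane | COc1cc2OC(C)(C)C=Cc2c(OCOC)c1C1SCCCS1 | intermediate
9 | (R)-styrene oxide, (2R)-2-phenyloxirane | C1[C@H](O1)c1ccccc1 | starting material
10 | 2-lithio-2-[7-methoxy-5-(methoxymethoxy)-2,2-dimethyl-2H-chromen-6-yl]-1,3-dithiane (formed in the flask) | COc1cc2OC(C)(C)C=Cc2c(OCOC)c1C1([Li])SCCCS1 | intermediate
11 | lithium (1S)-2-{2-[7-methoxy-5-(methoxymethoxy)-2,2-dimethyl-2H-chromen-6-yl]-1,3-dithian-2-yl}-1-phenylethan-1-olate (formed in the flask) | COc1cc2OC(C)(C)C=Cc2c(OCOC)c1C1(C[C@H]([O-])c2ccccc2)SCCCS1.[Li+] | intermediate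
12 | (1S)-2-{2-[7-methoxy-5-(methoxymethoxy)-2,2-dimethyl-2H-chromen-6-yl]-1,3-dithian-2-yl}-1-phenylethan-1-ol | COc1cc2OC(C)(C)C=Cc2c(OCOC)c1C1(C[C@H](O)c2ccccc2)SCCCS1 | intermediate
13 | (3S)-3-hydroxy-1-[7-methoxy-5-(methoxymethoxy)-2,2-dimethyl-2H-chromen-6-yl]-3-phenylpropan-1-one | COc1cc2OC(C)(C)C=Cc2c(OCOC)c1C(=O)C[C@H](O)c1ccccc1 | intermediate
14 | (3S)-3-hydroxy-1-(5-hydroxy-7-methoxy-2,2-dimethyl-2H-chromen-6-yl)-3-phenylpropan-1-one | COc1cc2OC(C)(C)C=Cc2c(O)c1C(=O)C[C@H](O)c1ccccc1 | target

**Step count and risks**

Total step count: 6. Longest linear sequence: 6 steps (1 → 14).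

Step 4 (most at risk). Metalation of the doubly ortho-substituted aryl dithiane may be slow or incomplete, and the crowded tertiary carbanion may attack the epoxide sluggishly. Ring lithiation at C8, attack of leftover n-BuLi on the epoxide, or opening at the benzylic carbon could then take over. The fallback builds the chain with normal polarity and sets C3' with a catalyst. It sets out from aldehyde 4. MOM protection (MOMCl, i-Pr2NEt, CH2Cl2, 40 °C) should give 7-methoxy-5-(methoxymethoxy)-2,2-dimethyl-2H-chromene-6-carbaldehyde F1. MeMgBr (THF, 0 °C) should give racemic 1-[7-methoxy-5-(methoxymethoxy)-2,2-dimethyl-2H-chromen-6-yl]ethan-1-ol F2. Dess–Martin periodinane (CH2Cl2, NaHCO3) should give the methyl ketone 1-[7-methoxy-5-(methoxymethoxy)-2,2-dimethyl-2H-chromen-6-yl]ethan-1-one F3. Claisen–Schmidt condensation with benzaldehyde (KOH, EtOH, rt) should give the chalcone (2E)-1-[7-methoxy-5-(methoxymethoxy)-2,2-dimethyl-2H-chromen-6-yl]-3-phenylprop-2-en-1-one F4. Juliá–Colonna epoxidation (poly-D-leucine, urea–H2O2, DBU, THF) uses the mirror image of the catalyst that turns chalcones into (2R,3S)-epoxides, and should give [(2S,3R)-3-phenyloxiran-2-yl][7-methoxy-5-(methoxymethoxy)-2,2-dimethyl-2H-chromen-6-yl]methanone F5. SmI2 (THF–MeOH, −78 °C) should then cleave only the Cα–O bond, keeping the benzylic C–O bond and its configuration. This returns to the route at 13, which goes on through step 6. The enantiomeric purity would then depend on the epoxidation of a twisted, doubly ortho-substituted enone and would have to be checked.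

Step 1. The condensation may leak to C5, the carbon between the 4-OH and the methoxy group, giving the isomeric chromene, and prenal may oligomerise under amine catalysis. The fallback moves the C–C bond formation into an intramolecular sigmatropic shift and sets out from 1. Alkylation of the non-chelated 4-OH with 3-chloro-3-methylbut-1-yne (K2CO3, KI, acetone, reflux) should give 2-hydroxy-6-methoxy-4-[(2-methylbut-3-yn-2-yl)oxy]benzaldehyde F6. Heating (N,N-diethylaniline, 180 °C) should trigger an aromatic propargyl Claisen rearrangement towards C3, which has the higher double-bond character to C4 in the chelated aldehyde. Enolisation, a [1,5]-hydrogen shift and oxa-6π electrocyclisation then lead back to the route at 4.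

Step 6. Acid may promote loss of water from the β-hydroxy ketone, followed by ring closure of the freed phenol onto the resulting enone, or may attack the chromene double bond, in competition with acetal hydrolysis. The fallback reverses the order of unmasking and sets out from 12. The MOM group is removed first (HCl, i-PrOH–THF, 40 °C) while the carbonyl is still a dithiane, so that no enolisable β-hydroxy ketone is exposed to acid. This should give (1S)-2-[2-(5-hydroxy-7-methoxy-2,2-dimethyl-2H-chromen-6-yl)-1,3-dithian-2-yl]-1-phenylethan-1-ol F7. Near-neutral alkylative hydrolysis (MeI, CaCO3, MeCN–H2O, 40 °C) then frees the ketone and returns directly to 14.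

**Further compounds**

F1 | step 4 | 7-methoxy-5-(methoxymethoxy)-2,2-dimethyl-2H-chromene-6-carbaldehyde | COc1cc2OC(C)(C)C=Cc2c(OCOC)c1C=O
F2 | step 4 | rac-1-[7-methoxy-5-(methoxymethoxy)-2,2-dimethyl-2H-chromen-6-yl]ethan-1-ol | COc1cc2OC(C)(C)C=Cc2c(OCOC)c1C(C)O
F3 | step 4 | 1-[7-methoxy-5-(methoxymethoxy)-2,2-dimethyl-2H-chromen-6-yl]ethan-1-one | COc1cc2OC(C)(C)C=Cc2c(OCOC)c1C(C)=O
F4 | step 4 | (2E)-1-[7-methoxy-5-(methoxymethoxy)-2,2-dimethyl-2H-chromen-6-yl]-3-phenylprop-2-en-1-one | COc1cc2OC(C)(C)C=Cc2c(OCOC)c1C(=O)/C=C/c1ccccc1
F5 | step 4 | [(2S,3R)-3-phenyloxiran-2-yl][7-methoxy-5-(methoxymethoxy)-2,2-dimethyl-2H-chromen-6-yl]methanone | COc1cc2OC(C)(C)C=Cc2c(OCOC)c1C(=O)[C@H]1O[C@@H]1c1ccccc1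
F6 | step 1 | 2-hydroxy-6-methoxy-4-[(2-methylbut-3-yn-2-yl)oxy]benzaldehyde | COc1cc(OC(C)(C)C#C)cc(O)c1C=O
F7 | step 6 | (1S)-2-[2-(5-hydroxy-7-methoxy-2,2-dimethyl-2H-chromen-6-yl)-1,3-dithian-2-yl]-1-phenylethan-1-ol | COc1cc2OC(C)(C)C=Cc2c(O)c1C1(C[C@H](O)c2ccccc2)SCCCS1
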